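**Retrosynthetic overview**
- Target ⇐ one-pot double Shi epoxidation and carboxylic-acid epoxide-opening lactonisation of a macrocyclic (3E,11E)-dienoic acid; the oxirane and the δ-lactone form together, last (sets C3, C4, C11, C12).
- 14-Membered carbocycle (first ring of the target) ⇐ asymmetric Ni/Cr (Nozaki–Hiyama–Kishi) closure of C7–C8 from an ω-formyl 2-bromo-1-alkene (sets C7).
- Seco acid ⇐ Cu-catalysed anti-SN2′ opening of a 6-isopropenyl δ-lactone (gives E-C3=C4 and the free CO2H); this transient lactone comes from Grignard addition/lactonisation of a δ-oxo thioester.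
- C1/C15 ⇐ organocatalytic Mukaiyama–Michael addition of a thiopropionate silyl ketene acetal to a (2E,6E)-trienal.
- Trienal ⇐ cross-metathesis, Negishi coupling and Zr-catalysed carboalumination of hex-1-en-5-yne (fixes E-C11=C12).

Assumption: cembrane locants are used in the text (C1 = ring CH bearing the propionate unit, C3 = lactone carbinol, C7 = allylic carbinol, C11/C12 = oxirane); the ent-Shi ketone and the Kishi ligand are taken as available catalysts.

**Step 1**
Reactants: 1 hex-1-en-5-yne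
Product: 3 (1E)-1-iodo-2-methylhexa-1,5-diene, via alkenyldimethylalane 2 (not isolated)
Conditions: AlMe3 (2 equiv), Cp2ZrCl2 (0.25 equiv), CH2Cl2, 0 °C→rt; then I2, THF, −30→0 °C
Reagents that add atoms: trimethylaluminium C[Al](C)C; iodine II
Why: Negishi Zr-catalysed carboalumination adds Me–Al syn across the terminal alkyne only (the 1-alkene is inert with Cp2ZrCl2) and iodinolysis with retention gives the E-trisubstituted vinyl iodide that fixes the later C11=C12 geometry.

**Step 2**
Reactants: 4 3-bromobut-3-en-1-ol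
Product: 5 2-bromo-4-iodobut-1-ene
Conditions: I2, PPh3, imidazole, CH2Cl2, 0 °C→rt
Reagents that add atoms: iodine II
Why: Appel-type iodination of a primary alcohol, which leaves the 2-bromoalkene untouched.

**Step 3**
Reactants: 3 (1E)-1-iodo-2-methylhexa-1,5-diene; 5 2-bromo-4-iodobut-1-ene
Product: 7 (5E)-2-bromo-6-methyldeca-1,5,9-triene, via alkylzinc iodide 6 (not isolated)
Conditions: 5, Zn dust, LiCl, THF, 35 °C; then 3, Pd(PPh3)4 (3 mol%), THF, rt
Reagents that add atoms: none
Why: Negishi sp3–sp2 cross-coupling in which Pd(0) inserts into the vinyl iodide far faster than into the 1,1-disubstituted vinyl bromide and the E geometry is retained.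

**Step 4**
Reactants: 7 (5E)-2-bromo-6-methyldeca-1,5,9-triene; 8 (E)-but-2-enal
Product: 9 (2E,6E)-10-bromo-6-methylundeca-2,6,10-trienal
Conditions: Hoveyda–Grubbs II (3 mol%), 8 (5 equiv), CH2Cl2, 40 °C
Reagents that add atoms: none
Why: Olefin cross-metathesis of the only monosubstituted alkene with crotonaldehyde gives the E-enal, while the trisubstituted alkene and the bromoalkene do not react.

**Step 5**
Reactants: 10 S-ethyl propanethioate
Product: 12 {[(1Z)-1-(ethylsulfanyl)prop-1-en-1-yl]oxy}trimethylsilane, via lithium enolate 11 (not isolated)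
Conditions: LDA (1.05 equiv), THF, −78 °C; TMSCl, −78 °C→rt
Reagents that add atoms: chlorotrimethylsilane C[Si](C)(C)Cl
Why: Kinetic (Ireland-type) enolisation in THF gives the enolate with methyl trans to oxygen, and O-silylation traps it as the (Z)-silyl ketene thioacetal.

**Step 6**
Reactants: 9 (2E,6E)-10-bromo-6-methylundeca-2,6,10-trienal; 12 (Z)-silyl ketene thioacetal
Product: 13 S-ethyl (2S,3R,6E)-10-bromo-2,6-dimethyl-3-(2-oxoethyl)undeca-6,10-dienethioate
Conditions: (2S,5S)-5-benzyl-2-tert-butyl-3-methylimidazolidin-4-one·TFA (20 mol%), CH2Cl2/i-PrOH/H2O, −70 °C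
Reagents that add atoms: none
Why: Iminium-catalysed (MacMillan) Mukaiyama–Michael addition in which the catalyst shields the Si face of the β-carbon so that the nucleophile adds to the Re face (C1 = R), and the (Z)-ketene acetal reacts through an open transition state to the syn adduct (C15 = S).

**Step 7**
Reactants: 13 δ-oxo thioester; 14 isopropenylmagnesium bromide
Product: 16 (3S,4R)-4-[(3E)-7-bromo-3-methylocta-3,7-dien-1-yl]-3-methyl-6-(prop-1-en-2-yl)oxan-2-one (both C6 epimers), via magnesium alkoxide 15 (not isolated)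
Conditions: 14 (1.1 equiv), THF, −78 °C; warm to rt; 1 M HCl
Reagents that add atoms: none
Why: Chemoselective Grignard 1,2-addition to the aldehyde (the thioester is spared at −78 °C) followed by acyl substitution of the thioester by the alkoxide closes the δ-lactone; the new carbinol centre is formed unselectively but is erased in step 8, and any C15 epimer can be equilibrated in this lactone to the needed trans 3-Me/4-alkyl isomer.

**Step 8**
Reactants: 16 vinyl δ-lactone; 17 (1,3-dioxolan-2-ylmethyl)magnesium bromide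
Product: 19 (2S,3R,6E)-10-bromo-2,6-dimethyl-3-[(2E)-3-methyl-6-oxohex-2-en-1-yl]undeca-6,10-dienoic acid, via dioxolane acid 18 (not isolated)
Conditions: 17 (2 equiv), CuBr·SMe2 (0.2 equiv), THF/Me2S, −40→0 °C; then 2 M HCl, THF, rt
Reagents that add atoms: water O
Why: Cu-catalysed anti-SN2′ alkylative opening of the allylic lactone (as in cuprate SN2′ reactions of 2-methylallylic esters) attacks the terminal CH2, giving the E-trisubstituted C3=C4 alkene and the free acid from either lactone epimer, and the acidic work-up hydrolyses the dioxolane to the aldehyde.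

**Step 9**
Reactants: 19 ω-formyl bromoalkene acid
Product: 22 (2S)-2-[(1R,3E,7R,11E)-7-hydroxy-4,12-dimethyl-8-methylidenecyclotetradeca-3,11-dien-1-yl]propanoic acid, via trimethylsilyl ester 20 (not isolated), via bis-silyl macrocycle 21 (not isolated)
Conditions: TMSCl (3 equiv), Et3N (1.1 equiv), MeCN, rt; slow addition (12 h, 2 mM) to CrCl2 (15 mol%), Kishi oxazoline–sulfonamide ligand (17 mol%, enantiomer giving 7R), NiCl2·(2,9-dimethylphenanthroline) (3 mol%), Mn (3 equiv), LiCl, MeCN, rt; then 10% aq. citric acid, THF, rt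
Reagents that add atoms: none
Why: Catalytic asymmetric Nozaki–Hiyama–Kishi macrocyclisation in which Ni(0) inserts into the 2-bromoalkene and the alkenyl-Cr(III) species adds to the aldehyde inside the chiral sulfonamide complex, closing the 14-membered ring and setting C7 (R) by ligand control, with the acid masked in situ as its silyl ester and TMSCl/Mn turning the chromium over.

**Step 10 (key step)**
Reactants: 22 macrocyclic hydroxy dienoic acid
Product: 24 target (1R,3R,4S,7R,11S,12S,15S)-11,12-epoxy-4,7-dihydroxycembr-8(19)-en-16,3-olide, via bis-epoxy acid 23 (not isolated)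
Conditions: ent-Shi ketone (1,2:4,5-di-O-isopropylidene-β-L-erythro-2,3-hexodiulo-2,6-pyranose, 0.6 equiv), Oxone (3 equiv), K2CO3, Bu4NHSO4 (cat.), MeCN/DMM–aq. Na2B4O7/EDTA (pH 10.5), 0 °C, 2 h; then NaH2PO4 to pH 5–6, EtOAc/H2O, rt
Reagents that add atoms: Oxone (potassium peroxymonosulfate) [K+].[O-]S(=O)(=O)OO
Why: Shi asymmetric epoxidation (chiral dioxirane, spiro transition state) converts both E-trisubstituted alkenes into the (3S,4S)- and (11S,12S)-oxiranes while the deactivated 1,1-disubstituted allylic-alcohol alkene is left, and on mild acidification the C16 acid opens the 3,4-oxirane by 6-exo attack with inversion at C3 (neighbouring-group lactonisation of a δ,ε-epoxy acid), so the oxirane and δ-lactone rings and C3 (R), C4 (S), C11 (S), C12 (S) are set in one operation.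

**Compound list**
1 | hex-1-en-5-yne | C=CCCC#C | starting material
2 | dimethyl[(1E)-2-methylhexa-1,5-dien-1-yl]alumane | C[Al](C)/C=C(C)/CCC=C | intermediate
3 | (1E)-1-iodo-2-methylhexa-1,5-diene | I/C=C(C)/CCC=C | intermediate
4 | 3-bromobut-3-en-1-ol | C=C(Br)CCO | starting material
5 | 2-bromo-4-iodobut-1-ene | C=C(Br)CCI | intermediate
6 | (3-bromobut-3-en-1-yl)zinc iodide | C=C(Br)CC[Zn]I | intermediate
7 | (5E)-2-bromo-6-methyldeca-1,5,9-triene | C=C(Br)CC/C=C(C)/CCC=C | intermediate
8 | (E)-but-2-enal (crotonaldehyde) | C/C=C/C=O | starting material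
9 | (2E,6E)-10-bromo-6-methylundeca-2,6,10-trienal | C=C(Br)CC/C=C(C)/CC/C=C/C=O | intermediate
10 | S-ethyl propanethioate | CCC(=O)SCC | starting material
11 | lithium (1Z)-1-(ethylsulfanyl)prop-1-en-1-olate | C/C=C(\SCC)[O-].[Li+] | intermediate
12 | {[(1Z)-1-(ethylsulfanyl)prop-1-en-1-yl]oxy}trimethylsilane | C/C=C(\SCC)O[Si](C)(C)C | intermediate
13 | S-ethyl (2S,3R,6E)-10-bromo-2,6-dimethyl-3-(2-oxoethyl)undeca-6,10-dienethioate | C=C(Br)CC/C=C(C)/CC[C@H](CC=O)[C@H](C)C(=O)SCC | intermediate
14 | isopropenylmagnesium bromide | C=C(C)[Mg]Br | starting material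
15 | bromomagnesium alkoxide of S-ethyl (2S,3R,6E)-10-bromo-3-(2-hydroxy-3-methylbut-3-en-1-yl)-2,6-dimethylundeca-6,10-dienethioate (carbinol epimers) | C=C(Br)CC/C=C(C)/CC[C@H](CC(O[Mg]Br)C(C)=C)[C@H](C)C(=O)SCC | intermediate
16 | (3S,4R)-4-[(3E)-7-bromo-3-methylocta-3,7-dien-1-yl]-3-methyl-6-(prop-1-en-2-yl)oxan-2-one (both C6 epimers) | C=C(Br)CC/C=C(C)/CC[C@@H]1CC(C(C)=C)OC(=O)[C@H]1C | intermediate
17 | (1,3-dioxolan-2-ylmethyl)magnesium bromide | Br[Mg]CC1OCCO1 | starting material
18 | (2S,3R,6E)-10-bromo-3-[(2E)-5-(1,3-dioxolan-2-yl)-3-methylpent-2-en-1-yl]-2,6-dimethylundeca-6,10-dienoic acid | C=C(Br)CC/C=C(C)/CC[C@H](C/C=C(C)/CCC1OCCO1)[C@H](C)C(=O)O | intermediate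
19 | (2S,3R,6E)-10-bromo-2,6-dimethyl-3-[(2E)-3-methyl-6-oxohex-2-en-1-yl]undeca-6,10-dienoic acid | C=C(Br)CC/C=C(C)/CC[C@H](C/C=C(C)/CCC=O)[C@H](C)C(=O)O | intermediate
20 | trimethylsilyl ester of 19 | C=C(Br)CC/C=C(C)/CC[C@H](C/C=C(C)/CCC=O)[C@H](C)C(=O)O[Si](C)(C)C | intermediate
21 | trimethylsilyl (2S)-2-[(1R,3E,7R,11E)-4,12-dimethyl-8-methylidene-7-(trimethylsilyloxy)cyclotetradeca-3,11-dien-1-yl]propanoate | C=C1CC/C=C(C)/CC[C@H](C/C=C(C)/CC[C@H]1O[Si](C)(C)C)[C@H](C)C(=O)O[Si](C)(C)C | intermediate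
22 | (2S)-2-[(1R,3E,7R,11E)-7-hydroxy-4,12-dimethyl-8-methylidenecyclotetradeca-3,11-dien-1-yl]propanoic acid | C=C1CC/C=C(C)/CC[C@H](C/C=C(C)/CC[C@H]1O)[C@H](C)C(=O)O | intermediate
23 | (2S)-2-[(1R,3S,4S,7R,11S,12S)-3,4:11,12-diepoxy-7-hydroxy-4,12-dimethyl-8-methylidenecyclotetradecan-1-yl]propanoic acid | C=C1CC[C@@H]2O[C@@]2(C)CC[C@H](C[C@@H]3O[C@@]3(C)CC[C@H]1O)[C@H](C)C(=O)O | intermediate
24 | CNP0262409.1, (1R,3R,4S,7R,11S,12S,15S)-11,12-epoxy-4,7-dihydroxycembr-8(19)-en-16,3-olide | C=C1CC[C@@H]2O[C@@]2(C)CC[C@@H]2C[C@@H](OC(=O)[C@H]2C)[C@@](C)(O)CC[C@H]1O | target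

**Step count and risks**
Total step count: 10. Longest linear sequence: 8 steps (1, 3, 4, 6, 7, 8, 9, 10).

Step 10 is the most likely to fail. The macrocycle may present the wrong olefin face to the catalyst, or the free 7-OH may open the 3,4-oxirane to a transannular ether. The fallback forms the oxirane and lactone on the open chain and closes the carbocycle last. It sets out from 16: allylmagnesium bromide with CuBr·SMe2 (anti-SN2′) gives the heptadienyl acid F1; the same ent-Shi epoxidation and acidification, now on an acyclic substrate whose vinyl and bromoalkene groups are inert, gives the epoxy hydroxy lactone F2; TMS-imidazole masks the tertiary alcohol as the silyl ether F3, so that no lactol can form; ozonolysis of the terminal alkene (−78 °C, PPh3) gives the aldehyde F4; CrCl2/NiCl2 with the Kishi ligand closes the ring to the silylated macrocycle F5; TBAF/AcOH returns to the route at 24.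

Step 9 is second. The 2-bromoalkene may be sluggish, the silyl-ester masking may be incomplete, or ligand control at C7 may be poor. The fallback separates ring closure from the C7 stereocentre. It sets out from 19: TMSCHN2 gives the methyl ester aldehyde F6; stoichiometric CrCl2/NiCl2 in DMSO/THF at high dilution gives the macrocyclic hydroxy ester F7 as both C7 epimers; Dess–Martin oxidation gives the α-methylene ketone F8; (S)-Me-CBS/BH3·SMe2 reduction gives the 7R hydroxy ester F9; LiOH returns to the route at 22.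

Step 8 is third. Carbonyl attack on the lactone may compete, or E/Z selectivity in the SN2′ opening may be poor. The fallback replaces the kinetic Cu(I) anti-SN2′ with Pd(0) π-allyl chemistry. It sets out from 16: Pd(PPh3)4 ionises the vinyl lactone to the thermodynamically preferred syn π-allyl carboxylate, and (1,3-dioxolan-2-ylmethyl)zinc bromide couples at the unsubstituted terminus to give the E-olefin acid 18; the same HCl work-up returns to the route at 19. This fallback makes no new compound (F0).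

**Further compounds**
F1 | step 10 | (2S,3R,6E)-10-bromo-2,6-dimethyl-3-[(2E)-3-methylhepta-2,6-dien-1-yl]undeca-6,10-dienoic acid | C=C(Br)CC/C=C(C)/CC[C@H](C/C=C(C)/CCC=C)[C@H](C)C(=O)O
F2 | step 10 | (3S,4R,6R)-4-{2-[(2S,3S)-3-(3-bromobut-3-en-1-yl)-2-methyloxiran-2-yl]ethyl}-6-[(2S)-2-hydroxyhex-5-en-2-yl]-3-methyloxan-2-one | C=C(Br)CC[C@@H]1O[C@@]1(C)CC[C@@H]1C[C@@H](OC(=O)[C@H]1C)[C@@](C)(O)CCC=C
F3 | step 10 | trimethylsilyl ether of F2 at the tertiary alcohol | C=C(Br)CC[C@@H]1O[C@@]1(C)CC[C@@H]1C[C@@H](OC(=O)[C@H]1C)[C@@](C)(O[Si](C)(C)C)CCC=C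
F4 | step 10 | (4S)-4-[(2R,4R,5S)-4-{2-[(2S,3S)-3-(3-bromobut-3-en-1-yl)-2-methyloxiran-2-yl]ethyl}-5-methyl-6-oxooxan-2-yl]-4-(trimethylsilyloxy)pentanal | C=C(Br)CC[C@@H]1O[C@@]1(C)CC[C@@H]1C[C@@H](OC(=O)[C@H]1C)[C@@](C)(O[Si](C)(C)C)CCC=O
F5 | step 10 | 4-O-trimethylsilyl ether of 24 | C=C1CC[C@@H]2O[C@@]2(C)CC[C@@H]2C[C@@H](OC(=O)[C@H]2C)[C@@](C)(O[Si](C)(C)C)CC[C@H]1O
F6 | step 9 | methyl (2S,3R,6E)-10-bromo-2,6-dimethyl-3-[(2E)-3-methyl-6-oxohex-2-en-1-yl]undeca-6,10-dienoate | C=C(Br)CC/C=C(C)/CC[C@H](C/C=C(C)/CCC=O)[C@H](C)C(=O)OC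
F7 | step 9 | methyl (2S)-2-[(1R,3E,11E)-7-hydroxy-4,12-dimethyl-8-methylidenecyclotetradeca-3,11-dien-1-yl]propanoate (C7 epimers) | C=C1CC/C=C(C)/CC[C@H](C/C=C(C)/CCC1O)[C@H](C)C(=O)OC
F8 | step 9 | methyl (2S)-2-[(1R,3E,11E)-4,12-dimethyl-8-methylidene-7-oxocyclotetradeca-3,11-dien-1-yl]propanoate | C=C1CC/C=C(C)/CC[C@H](C/C=C(C)/CCC1=O)[C@H](C)C(=O)OC
F9 | step 9 | methyl (2S)-2-[(1R,3E,7R,11E)-7-hydroxy-4,12-dimethyl-8-methylidenecyclotetradeca-3,11-dien-1-yl]propanoate | C=C1CC/C=C(C)/CC[C@H](C/C=C(C)/CC[C@H]1O)[C@H](C)C(=O)OC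
F0 | step 8 | none | none
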